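**Retrosynthetic overview**

1. Locants: cyclopentane C1 (carbinol carbon with CH2OAc), C2, C3 (bears the chain Ca(CH3)=Cb–Cc=Cd–Ce(CH3)2OOH), C4, C5 (bears the cyclopentenone C1'–C2'(=O)–C3'=C4'–C5'(CH3)).
2. Side chain: the hydroperoxide is released last from a peroxyketal; Cc=Cd comes from cross-metathesis; the Z-Ca=Cb bond comes from an alkoxide-directed syn-carbomagnesiation of a propargylic alcohol grown from a C3 acetyl group.
3. Cyclopentenone (second ring): ring-closing metathesis at C3'=C4'; C1' and C5' are set by an Ireland–Claisen rearrangement of the (E)-crotyl ester of the C5 acetic acid arm; the enone is stored as its allylic alcohol until the penultimate step.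
4. Cyclopentane (first ring): the C2–C3 bond is closed by intramolecular α-allylation of a methyl ketone; C1 then follows from dihydroxylation of the exocyclic methylene and C3 from an epimerising bridged ketalisation; the acyclic precursor is (S)-limonene after ozonolytic ring opening and ene-chlorination, which also supplies C5.
5. Enabling feature: C1 carries two CH2 groups (C2 and the acetoxymethyl carbon), which with C1 form a 2-substituted allyl unit on C5, and C3 is the α-carbon of the latent methyl ketone Ca(=O)CH3, joined to C1 through C4–C5; this is the opened p-menthene skeleton, so ring C1–C5 closes 5-exo between C3 and C2.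

Key step: step 3

Remark: the ketal carbon in 9–16 and the carbinol carbon C2' in 16–30 are temporary stereocentres; their configuration has no bearing on the target.

**Step 1**
Reactants: 1 (S)-(−)-limonene
Product: 3 methyl (3S)-6-oxo-3-(prop-1-en-2-yl)heptanoate, via methoxy hydroperoxide 2 (not isolated)
Conditions: O3 (1 equiv), NaHCO3, CH2Cl2/MeOH, −78 °C; then Ac2O, Et3N, 0 → 25 °C
Reagents that add atoms: ozone, [O-][O+]=O; methanol, CO
Why: Criegee ozonolysis in methanol should cleave the electron-rich trisubstituted ring alkene in preference to the isopropenyl group, and dehydration of the trapped α-methoxy hydroperoxide gives the methyl ester beside the methyl ketone, while the limonene stereocentre becomes C5 untouched.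

**Step 2**
Reactants: 3 methyl (3S)-6-oxo-3-(prop-1-en-2-yl)heptanoate
Product: 4 methyl (3S)-3-(3-chloroprop-1-en-2-yl)-6-oxoheptanoate
Conditions: Ca(OCl)2, solid CO2, CH2Cl2/H2O, 0 °C
Reagents that add atoms: calcium hypochlorite, [Ca+2].[O-]Cl.[O-]Cl
Why: ene-type allylic chlorination of the 1,1-disubstituted alkene by hypochlorous acid should give the 2-substituted allyl chloride with loss of a methyl hydrogen and creates no stereocentre.

**Step 3**
Reactants: 4 methyl (3S)-3-(3-chloroprop-1-en-2-yl)-6-oxoheptanoate
Product: 7 methyl 2-[(1S)-4-acetyl-2-methylidenecyclopentyl]acetate (both C3 epimers), via enamine 5 (not isolated), via iminium salt 6 (not isolated)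
Conditions: Pd(PPh3)4 (5 mol%), pyrrolidine (0.3 equiv), Et3N (1.2 equiv), THF, 25 °C; aq. NH4Cl
Reagents that add atoms: none
Why: Pyrrolidine condenses with the methyl ketone to its enamines while zerovalent palladium ionises the allylic chloride to a 2-substituted π-allylpalladium cation; the C3 enamine carbon attacks an allyl terminus and hydrolysis of the iminium salt returns the ketone and the amine. The closest known reaction type is the organocatalytic Tsuji–Trost cyclisation (enamine/π-allylpalladium dual catalysis) of carbonyl compounds carrying an allylic halide, together with the intermolecular α-allylation of ketones under the same dual catalysis. The cyclopentane C1–C5 closes in the 5-exo mode with the central allyl carbon C1 inside the ring, and because both allyl termini are constitutionally equivalent either terminus gives the same methylenecyclopentane. The only new stereocentre, C3, is α to the ketone and is not controlled here but in step 5, whereas C5 is neither enolisable nor ionised and should keep its configuration. The step needs C3 over CH3 regioselectivity, which ring size secures (the methyl enamine could only close a seven-membered ring), and C- over N-allylation, which is secured because N-allylpyrrolidinium ions re-ionise under palladium. The ester is inert under enamine conditions, so the Claisen condensation that a metal enolate would risk should not arise.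

**Step 4**
Reactants: 7 methyl 2-[(1S)-4-acetyl-2-methylidenecyclopentyl]acetate
Product: 8 methyl 2-[4-acetyl-2-hydroxy-2-(hydroxymethyl)cyclopentyl]acetate (C1 hydroxyl trans and hydroxymethyl cis to the C5 arm; both C3 epimers)
Conditions: OsO4 (cat.), N-methylmorpholine N-oxide, acetone/H2O, 25 °C
Reagents that add atoms: N-methylmorpholine N-oxide, C[N+]1([O-])CCOCC1; water, O
Why: Upjohn dihydroxylation should deliver both oxygens to the exocyclic methylene from the ring face opposite the adjacent C5 arm, which places the tertiary hydroxyl trans and the hydroxymethyl group cis to that arm and so sets C1.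

**Step 5**
Reactants: 8 methyl 2-[4-acetyl-2-hydroxy-2-(hydroxymethyl)cyclopentyl]acetate
Product: 9 methyl 2-(1-hydroxy-4-methoxy-4-methyl-3-oxabicyclo[3.2.1]octan-7-yl)acetate (bridged methyl ketal, acetyl carbon cis to the C1 CH2O group)
Conditions: camphorsulfonic acid (cat.), MeOH, 3 Å molecular sieves, 45 °C
Reagents that add atoms: methanol, CO
Why: acid-catalysed intramolecular ketalisation can close the 3-oxabicyclo[3.2.1]octane only from the C3 epimer whose acetyl group is cis to the C1 hydroxymethyl group, and acid-catalysed enolisation should feed the other epimer into this sink, so C3 is set under thermodynamic control.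

**Step 6**
Reactants: 9 bridged methyl ketal methyl ester
Product: 10 (E)-but-2-enyl 2-(1-hydroxy-4-methoxy-4-methyl-3-oxabicyclo[3.2.1]octan-7-yl)acetate
Conditions: (E)-but-2-en-1-ol (excess), Ti(OiPr)4 (cat.), toluene, 90 °C
Reagents that add atoms: (E)-but-2-en-1-ol, C/C=C/CO
Why: titanate-mediated transesterification exchanges the methyl for the crotyl ester under neutral conditions that leave the ketal and all stereocentres alone.

**Step 7**
Reactants: 10 (E)-but-2-enyl ester
Product: 13 (2S,3R)-2-(1-hydroxy-4-methoxy-4-methyl-3-oxabicyclo[3.2.1]octan-7-yl)-3-methylpent-4-enoic acid, via silyl ketene acetal 11 (not isolated), via trimethylsilyl ester 12 (not isolated)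
Conditions: LiN(iPr)2 (2.2 equiv), THF, −78 °C; Me3SiCl; → 25 °C; then K2CO3, MeOH/H2O; pH 5 phosphate buffer
Reagents that add atoms: none
Why: Ireland–Claisen rearrangement of the kinetic enolate (C5 trans to OLi) with the (E)-crotyl group through a chair transition state should give the anti C1'/C5' pair, while allylic strain holds the C5–H bond in the enolate plane so that the crotyl unit adds to the face away from the quaternary C1, which fixes C1' relative to C5.

**Step 8**
Reactants: 13 pentenoic acid
Product: 14 (4S,5R)-4-(1-hydroxy-4-methoxy-4-methyl-3-oxabicyclo[3.2.1]octan-7-yl)-5-methylhepta-1,6-dien-3-one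
Conditions: vinyllithium (3.5 equiv), THF, −78 → 0 °C; inverse quench into aq. NH4Cl
Reagents that add atoms: vinyllithium, [Li]C=C
Why: ketone synthesis from a lithium carboxylate and an organolithium proceeds through a stable geminal dialkoxide that neither over-adds nor enolises, so C1' should not epimerise.

**Step 9**
Reactants: 14 vinyl ketone
Product: 15 (4R,5S)-5-(1-hydroxy-4-methoxy-4-methyl-3-oxabicyclo[3.2.1]octan-7-yl)-4-methylcyclopent-2-en-1-one (cis)
Conditions: second-generation Grubbs catalyst RuCl2(=CHPh)(H2IMes)(PCy3) (5 mol%), CH2Cl2, 40 °C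
Reagents that add atoms: none
Why: ring-closing metathesis of the vinyl ketone with the terminal vinyl group closes the cyclopent-2-enone under neutral conditions, so the cis C1'/C5' relationship from step 7 passes into the ring unchanged.

**Step 10**
Reactants: 15 cis-cyclopentenone
Product: 16 the corresponding cyclopent-2-en-1-ol (hydroxyl cis to the C1' substituent)
Conditions: NaBH4, CeCl3·7H2O, MeOH, −78 °C
Reagents that add atoms: none
Why: Luche 1,2-reduction masks the base-sensitive cis-enone as an allylic alcohol, hydride entering anti to the two cis substituents, and the new carbinol centre is removed again in step 22.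

**Step 11**
Reactants: 16 cyclopentenol ketal
Product: 17 1-[3-hydroxy-3-(hydroxymethyl)-4-(2-hydroxy-5-methylcyclopent-3-en-1-yl)cyclopentyl]ethan-1-one (acetyl cis to CH2OH)
Conditions: pyridinium p-toluenesulfonate (cat.), acetone/H2O, 25 °C
Reagents that add atoms: water, O
Why: mild acid hydrolysis of the mixed ketal is far faster than acid-catalysed enolisation of the liberated ketone, so C3 should keep its configuration.

**Step 12**
Reactants: 17 triol ketone
Product: 18 bis(tert-butyldimethylsilyl) ether of 17 at the primary and the secondary hydroxyl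
Conditions: t-BuMe2SiCl (2.3 equiv), imidazole, DMF, 25 °C
Reagents that add atoms: tert-butyldimethylsilyl chloride, CC(C)(C)[Si](C)(C)Cl
Why: silylation takes the primary and the secondary allylic hydroxyl but not the hindered tertiary one and traps the open hydroxy ketone form.

**Step 13**
Reactants: 18 bis-silyl ether ketone
Product: 21 propargylic alcohol (C3–C≡C–CH2OH), via enol phosphate 19 (not isolated), via lithium acetylide 20 (not isolated)
Conditions: LiN(iPr)2 (2.1 equiv), THF, −78 °C; ClP(O)(OEt)2; LiN(iPr)2 (2.5 equiv), −78 → 0 °C; (CH2O)n; aq. NH4Cl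
Reagents that add atoms: formaldehyde (as paraformaldehyde), C=O
Why: kinetic enolisation at the methyl group, O-phosphorylation, elimination of the enol phosphate to the acetylide and hydroxymethylation with formaldehyde turn the acetyl group into the propargylic alcohol without deprotonating C3.

**Step 14**
Reactants: 21 propargylic alcohol
Product: 22 (Z)-allylic alcohol (C3–C(CH3)=CH–CH2OH, C3 cis to CH2OH)
Conditions: MeMgBr (5 equiv), Fe(acac)3 (cat.), THF, −78 → 0 °C; aq. NH4Cl
Reagents that add atoms: methylmagnesium bromide, C[Mg]Br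
Why: alkoxide-directed iron-catalysed syn-carbomagnesiation puts methyl on the distal alkyne carbon and magnesium on the proximal one in a five-membered chelate, so protonation should give the Z trisubstituted alkene.

**Step 15**
Reactants: 22 (Z)-allylic alcohol
Product: 23 (Z)-enal
Conditions: MnO2, CH2Cl2, 25 °C
Reagents that add atoms: none
Why: manganese dioxide oxidises the primary allylic alcohol selectively under neutral conditions that should retain the Z geometry.

**Step 16**
Reactants: 23 (Z)-enal
Product: 24 (Z)-1,3-diene (C3–C(CH3)=CH–CH=CH2)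
Conditions: Ph3PCH3Br, KN(SiMe3)2, THF, −78 → 0 °C
Reagents that add atoms: methyltriphenylphosphonium bromide, C[P+](c1ccccc1)(c1ccccc1)c1ccccc1.[Br-]
Why: Wittig methylenation of the aldehyde gives the terminal vinyl group needed for cross-metathesis without touching the trisubstituted alkene.

**Step 17**
Reactants: 25 2-methylbut-3-en-2-ol
Product: 26 2-methylbut-3-en-2-yl hydroperoxide
Conditions: 50% aq. H2O2, H2SO4 (cat.), 0 °C
Reagents that add atoms: hydrogen peroxide, OO
Why: acid-catalysed SN1 perhydrolysis of the tertiary allylic alcohol traps the allyl cation at its tertiary terminus.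

**Step 18**
Reactants: 26 2-methylbut-3-en-2-yl hydroperoxide
Product: 27 2-[(2-methoxypropan-2-yl)peroxy]-2-methylbut-3-ene
Conditions: 2-methoxypropene, pyridinium p-toluenesulfonate (cat.), CH2Cl2, 0 °C
Reagents that add atoms: 2-methoxypropene, COC(C)=C
Why: acid-catalysed addition of the hydroperoxide to the enol ether gives a base-stable peroxyketal that tolerates ruthenium carbenes and fluoride.

**Step 19**
Reactants: 24 (Z)-1,3-diene; 27 peroxyketal olefin
Product: 28 (2Z,4E)-diene peroxyketal, bis-silyl ether
Conditions: second-generation Hoveyda–Grubbs catalyst RuCl2(=CH-C6H4-2-OiPr)(H2IMes) (5 mol%), 27 (3 equiv), CH2Cl2, 40 °C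
Reagents that add atoms: none
Why: cross-metathesis of the terminal vinyl group with the hindered tertiary allylic olefin, which does not homodimerise, should give the E disubstituted alkene, while the trisubstituted Z alkene and the unstrained cyclopentene stay out of the reaction.

**Step 20**
Reactants: 28 bis-silyl ether
Product: 29 triol peroxyketal
Conditions: Bu4NF, THF, 0 → 25 °C
Reagents that add atoms: none
Why: fluoride-mediated desilylation frees the primary and the secondary hydroxyl, the peroxyketal being stable to base.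

**Step 21**
Reactants: 29 triol peroxyketal
Product: 30 primary acetate
Conditions: AcCl (1.05 equiv), 2,4,6-collidine, CH2Cl2, −78 °C
Reagents that add atoms: acetyl chloride, CC(Cl)=O
Why: acylation at low temperature with a hindered pyridine base should select the primary hydroxyl over the secondary allylic and the tertiary one.

**Step 22**
Reactants: 30 primary acetate
Product: 31 cis-cyclopentenone peroxyketal
Conditions: Dess–Martin periodinane, NaHCO3, CH2Cl2, 0 °C
Reagents that add atoms: none
Why: buffered Dess–Martin oxidation returns the allylic alcohol to the cyclopent-2-enone under neutral conditions that should not epimerise C1'.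

**Step 23**
Reactants: 31 cis-cyclopentenone peroxyketal
Product: 32 CNP0204569.1
Conditions: pyridinium p-toluenesulfonate (cat.), MeOH, 0 °C
Reagents that add atoms: none
Why: acid-catalysed methanolysis of the 2-methoxyprop-2-yl peroxyketal releases the tertiary hydroperoxide under conditions too mild to enolise the enone or cleave the acetate.

**Compound list**

1 | (S)-(−)-limonene | CC1=CC[C@H](CC1)C(C)=C | starting material
2 | (5S)-7-hydroperoxy-7-methoxy-5-(prop-1-en-2-yl)heptan-2-one | CC(=O)CC[C@H](C(C)=C)CC(OC)OO | intermediate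
3 | methyl (3S)-6-oxo-3-(prop-1-en-2-yl)heptanoate | CC(=O)CC[C@H](C(C)=C)CC(=O)OC | intermediate
4 | methyl (3S)-3-(3-chloroprop-1-en-2-yl)-6-oxoheptanoate | CC(=O)CC[C@H](C(=C)CCl)CC(=O)OC | intermediate
5 | pyrrolidine enamine of 4 (C=C towards C3) | CC(=CC[C@H](C(=C)CCl)CC(=O)OC)N1CCCC1 | intermediate
6 | cyclised pyrrolidinium (iminium) chloride of 7 | C=C1CC(C(C)=[N+]2CCCC2)C[C@H]1CC(=O)OC.[Cl-] | intermediate
7 | methyl 2-[(1S)-4-acetyl-2-methylidenecyclopentyl]acetate (both C3 epimers) | C=C1CC(C(C)=O)C[C@H]1CC(=O)OC | intermediate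
8 | methyl 2-[4-acetyl-2-hydroxy-2-(hydroxymethyl)cyclopentyl]acetate (OH trans, CH2OH cis to the C5 arm; both C3 epimers) | OC[C@@]1(O)CC(C(C)=O)C[C@H]1CC(=O)OC | intermediate
9 | methyl 2-(1-hydroxy-4-methoxy-4-methyl-3-oxabicyclo[3.2.1]octan-7-yl)acetate | COC1(C)OC[C@@]2(O)C[C@@H]1C[C@H]2CC(=O)OC | intermediate
10 | (E)-but-2-enyl ester of 9 | COC1(C)OC[C@@]2(O)C[C@@H]1C[C@H]2CC(=O)OC/C=C/C | intermediate
11 | bis(trimethylsilyl) ketene acetal of 10 (C5 trans to OSiMe3) | COC1(C)OC[C@@]2(O[Si](C)(C)C)C[C@@H]1C[C@H]2/C=C(/O[Si](C)(C)C)OC/C=C/C | intermediate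
12 | trimethylsilyl ester of 13 with tertiary OSiMe3 | COC1(C)OC[C@@]2(O[Si](C)(C)C)C[C@@H]1C[C@H]2[C@@H](C(=O)O[Si](C)(C)C)[C@H](C)C=C | intermediate
13 | (2S,3R)-2-(bridged ketal-7-yl)-3-methylpent-4-enoic acid | COC1(C)OC[C@@]2(O)C[C@@H]1C[C@H]2[C@@H](C(O)=O)[C@H](C)C=C | intermediate
14 | (4S,5R)-4-(bridged ketal-7-yl)-5-methylhepta-1,6-dien-3-one | COC1(C)OC[C@@]2(O)C[C@@H]1C[C@H]2[C@@H](C(=O)C=C)[C@H](C)C=C | intermediate
15 | (4R,5S)-5-(bridged ketal-7-yl)-4-methylcyclopent-2-en-1-one | COC1(C)OC[C@@]2(O)C[C@@H]1C[C@H]2[C@H]3C(=O)C=C[C@H]3C | intermediate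
16 | cyclopent-2-en-1-ol from 15 (OH cis to the C1' substituent) | COC1(C)OC[C@@]2(O)C[C@@H]1C[C@H]2[C@H]3[C@@H](O)C=C[C@H]3C | intermediate
17 | triol methyl ketone (acetyl at C3 cis to CH2OH) | OC[C@@]1(O)C[C@@H](C(C)=O)C[C@H]1[C@H]2[C@@H](O)C=C[C@H]2C | intermediate
18 | bis(tert-butyldimethylsilyl) ether of 17 | CC(C)(C)[Si](C)(C)OC[C@@]1(O)C[C@@H](C(C)=O)C[C@H]1[C@H]2[C@@H](O[Si](C)(C)C(C)(C)C)C=C[C@H]2C | intermediate
19 | terminal enol diethyl phosphate of 18 (lithium alkoxide) | CC(C)(C)[Si](C)(C)OC[C@@]1(O[Li])C[C@@H](C(=C)OP(=O)(OCC)OCC)C[C@H]1[C@H]2[C@@H](O[Si](C)(C)C(C)(C)C)C=C[C@H]2C | intermediate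
20 | lithium acetylide (lithium alkoxide) | CC(C)(C)[Si](C)(C)OC[C@@]1(O[Li])C[C@@H](C#C[Li])C[C@H]1[C@H]2[C@@H](O[Si](C)(C)C(C)(C)C)C=C[C@H]2C | intermediate
21 | propargylic alcohol | CC(C)(C)[Si](C)(C)OC[C@@]1(O)C[C@@H](C#CCO)C[C@H]1[C@H]2[C@@H](O[Si](C)(C)C(C)(C)C)C=C[C@H]2C | intermediate
22 | (Z)-3-methylallylic alcohol | CC(C)(C)[Si](C)(C)OC[C@@]1(O)C[C@@H](/C(C)=C\CO)C[C@H]1[C@H]2[C@@H](O[Si](C)(C)C(C)(C)C)C=C[C@H]2C | intermediate
23 | (Z)-enal | CC(C)(C)[Si](C)(C)OC[C@@]1(O)C[C@@H](/C(C)=C\C=O)C[C@H]1[C@H]2[C@@H](O[Si](C)(C)C(C)(C)C)C=C[C@H]2C | intermediate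
24 | (Z)-1,3-diene | CC(C)(C)[Si](C)(C)OC[C@@]1(O)C[C@@H](/C(C)=C\C=C)C[C@H]1[C@H]2[C@@H](O[Si](C)(C)C(C)(C)C)C=C[C@H]2C | intermediate
25 | 2-methylbut-3-en-2-ol | CC(C)(O)C=C | starting material
26 | 2-methylbut-3-en-2-yl hydroperoxide | CC(C)(OO)C=C | intermediate
27 | 2-[(2-methoxypropan-2-yl)peroxy]-2-methylbut-3-ene | COC(C)(C)OOC(C)(C)C=C | intermediate
28 | (2Z,4E)-diene peroxyketal, bis-silyl ether | CC(C)(C)[Si](C)(C)OC[C@@]1(O)C[C@@H](/C(C)=C\C=C\C(C)(C)OOC(C)(C)OC)C[C@H]1[C@H]2[C@@H](O[Si](C)(C)C(C)(C)C)C=C[C@H]2C | intermediate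
29 | triol peroxyketal | OC[C@@]1(O)C[C@@H](/C(C)=C\C=C\C(C)(C)OOC(C)(C)OC)C[C@H]1[C@H]2[C@@H](O)C=C[C@H]2C | intermediate
30 | primary acetate of 29 | CC(=O)OC[C@@]1(O)C[C@@H](/C(C)=C\C=C\C(C)(C)OOC(C)(C)OC)C[C@H]1[C@H]2[C@@H](O)C=C[C@H]2C | intermediate
31 | cis-cyclopentenone peroxyketal | CC(=O)OC[C@@]1(O)C[C@@H](/C(C)=C\C=C\C(C)(C)OOC(C)(C)OC)C[C@H]1[C@H]1C(=O)C=C[C@H]1C | intermediate
32 | CNP0204569.1 | CC(=O)OC[C@@]1(O)C[C@@H](/C(C)=C\C=C\C(C)(C)OO)C[C@H]1[C@H]1C(=O)C=C[C@H]1C | target

**Step count**

Total step count: 23. Longest linear sequence: 21 steps (steps 1–16 and 19–23); steps 17–18 prepare the metathesis partner.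

**Steps most likely to fail**

Step 3. Enamine formation from the methyl ketone may be slow and the amine may be consumed by N-allylation, so the cyclisation could stall or give oligomers. The fallback replaces the catalytic enamine by a regiodefined enolate. It sets out from 4: Me3SiCl, NaI and Et3N in MeCN should give the more substituted trimethylsilyl enol ether and exchange chloride for iodide (Finkelstein), giving the silyl enol ether iodide F1. Anhydrous Bu4NF in THF then releases the C3 enolate, which closes the ring by 5-exo-tet displacement, and the route is rejoined at 7.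

Step 5. Equilibration at C3 may be incomplete, or the hydroxymethyl group may be diverted into lactonisation with the C5 ester, so the ketal sink might not collect all material. The fallback sets C3 by reagent-directed hydrogen delivery instead of equilibration. It sets out from 8: t-BuMe2SiCl and imidazole give the primary silyl ether F2. Dehydrogenation with 2-iodoxybenzoic acid in DMSO at 65 °C gives the ring enone F3 (its C3=C4 isomer would serve equally). Hydrogenation with H2 and [Ir(cod)(PCy3)(py)]PF6 in CH2Cl2, directed by the C1 tertiary hydroxyl to its own face, gives the cis ketone F4. Camphorsulfonic acid in MeOH removes the silyl group and closes the ketal, rejoining at 9.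

Step 7. Facial selectivity of the rearrangement may be poor, or the enolate geometry may erode, giving C1'/C5' diastereomers. The fallback builds the cyclopentenone by annulation and sets both centres by hydrogenation. It sets out from 9: (i-Bu)2AlH in CH2Cl2 at −78 °C gives the aldehyde F5. A Stetter reaction with but-3-en-2-one (3-benzyl-5-(2-hydroxyethyl)-4-methylthiazolium chloride, Et3N, EtOH) gives the 1,4-diketone F6. Aldol condensation with KOH in MeOH gives the 2-substituted 3-methylcyclopent-2-enone F7. Hydrogenation over Pd/C, syn and from the face away from C1 as allylic strain dictates, gives the cis-cyclopentanone F8. Kinetic enolisation with LiN(iPr)2 and Me3SiCl gives the silyl enol ether F9, and Saegusa–Ito oxidation with Pd(OAc)2 in MeCN, followed by a buffered KF work-up, rejoins the route at 15.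

**Further compounds**

F1 | step 3 | methyl (3S)-3-(3-iodoprop-1-en-2-yl)-6-(trimethylsilyloxy)hept-5-enoate | CC(O[Si](C)(C)C)=CC[C@H](C(=C)CI)CC(=O)OC
F2 | step 5 | primary tert-butyldimethylsilyl ether of 8 | CC(C)(C)[Si](C)(C)OC[C@@]1(O)CC(C(C)=O)C[C@H]1CC(=O)OC
F3 | step 5 | ring enone (1-acetylcyclopentene, C2=C3) from F2 | CC(C)(C)[Si](C)(C)OC[C@@]1(O)C=C(C(C)=O)C[C@H]1CC(=O)OC
F4 | step 5 | cis ketone (acetyl cis to the silyloxymethyl group) | CC(C)(C)[Si](C)(C)OC[C@@]1(O)C[C@@H](C(C)=O)C[C@H]1CC(=O)OC
F5 | step 7 | 2-(bridged ketal-7-yl)acetaldehyde | COC1(C)OC[C@@]2(O)C[C@@H]1C[C@H]2CC=O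
F6 | step 7 | 1-(bridged ketal-7-yl)hexane-2,5-dione | COC1(C)OC[C@@]2(O)C[C@@H]1C[C@H]2CC(=O)CCC(C)=O
F7 | step 7 | 2-(bridged ketal-7-yl)-3-methylcyclopent-2-en-1-one | COC1(C)OC[C@@]2(O)C[C@@H]1C[C@H]2C3=C(C)CCC3=O
F8 | step 7 | cis-2-(bridged ketal-7-yl)-3-methylcyclopentan-1-one | COC1(C)OC[C@@]2(O)C[C@@H]1C[C@H]2[C@H]3C(=O)CC[C@H]3C
F9 | step 7 | trimethylsilyl enol ether of F8 towards C3' (tertiary OSiMe3) | COC1(C)OC[C@@]2(O[Si](C)(C)C)C[C@@H]1C[C@H]2[C@H]3C(O[Si](C)(C)C)=CC[C@H]3C
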